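Where does the solid first end groups charge of the flask sit at 20 min: in links, or still in first end groups?

| flask | solid first end groups | second end groups | remark | time |
|---|---|---|---|---|
| larch | 16 mM | 31 mM | run made earlier |  |
| cedar | 23 mM | 31 mM | run made earlier |  |
| ash | 31 mM | 62 mM | run made earlier |  |
| flask | 31 mM | 31.0 mM |  | 20 min |

| run | time / min | links / % | first end groups / % | solid first end groups / % |
|---|---|---|---|---|
| larch | 2.00 | 28.8 | 2.2 | 69.8 |
| larch | 4.00 | 60.5 | 1.9 | 38.2 |
| larch | 6.00 | 90.0 | 2.9 | 7.7 |
| larch | 8.00 | 100.0 | 0 | 0.1 |
| larch | 10.0 | 99.6 | 0 | 0.4 |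
| larch | 12.0 | 100.0 | 0.2 | 0.3 |
| cedar | 2.00 | 20.5 | 0.9 | 78.7 |
| cedar | 4.00 | 41.3 | 1.7 | 57.1 |
| cedar | 6.00 | 62.4 | 2.3 | 35.0 |
| cedar | 8.00 | 83.6 | 2.6 | 14.9 |
| cedar | 10.0 | 99.9 | 0.6 | 0 |
| cedar | 12.0 | 100.1 | 0.2 | 0.3 |
| ash | 1.00 | 7.5 | 1.0 | 91.8 |
| ash | 3.00 | 24.1 | 0.3 | 75.5 |
| ash | 6.00 | 48.4 | 0.4 | 51.7 |
| ash | 8.00 | 64.3 | 0.5 | 35.3 |
| ash | 12.0 | 96.3 | 0.8 | 2.9 |

(standard deviation of a reading: 0.3 percentage points)

- what is said of links includes crystals
- crystals, solid first end groups is a solid; its amount is given per volume of the solution
- what may be going on: first end groups + second end groups -> links + by-product; crystals <-> links; solid first end groups <-> first end groups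
- at the start none of the solid first end groups is in solution
- first end groups means what is dissolved; the solid is not counted in it

- the species in which most of what was charged as solid first end groups, at 20 min sits (first end groups / links)
- the largest share itself, whichever of these holds it, in percent of the solid first end groups charged

The ledger follows the 31.0 mM of second end groups, which match the solid charge mole for mole, so both are the limiting reagent.

Income comes first. Links appear at 2.42 mM min⁻¹ in the larch run up to 4.00 min, 2.40 mM min⁻¹ in the cedar run up to 8.00 min, and 2.49 mM min⁻¹ in the ash run up to 8.00 min, although the charges differ. Their mean, 2.44 mM min⁻¹, is the feed rate, the amount of solid that dissolves and becomes links per minute while solid lasts. Dissolution is read here as the rate-limiting step, zero-order in the solid.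

Entry one: at the feed rate the solid of the flask is reckoned to last 12.7 min, shorter than 20 min, so it is booked into links and 7.29 min remain.

Entry two: from then on, c(first end groups) and c(second end groups) are taken as equal in the flask, the two charges being equal. The larch reading at 6.00 min gives k, the feed over the product of both concentrations, as 0.317 mM⁻¹ min⁻¹.

Entry three: the reciprocal of c grows by k per minute. Neglecting its starting value, about 0.434 mM stays unreacted, so the books close with links at 98.6 %.

The forecast says links at 98.8 %, within 96.5 % to 99.5 %, on the ground that “dissolution is limiting and is effectively zero-order”. Its share and this reckoning differ by 0.2 percentage points.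

The flask gives links at 98.8 %.

    first end groups + second end groups → links + by-product (k = 5.40 M⁻¹ s⁻¹)
    crystals ⇌ links, rate k2*(cs2 - [links]) while solid is left; crystals form when [links] > cs2 (solubility = 23.0 mM, k = 0.110 s⁻¹)
    solid first end groups ⇌ first end groups, rate k3*(cs3 - [first end groups]) while solid is left; crystals form when [first end groups] > cs3 (solubility = 9.90 mM, k = 0.00430 s⁻¹)

At 20.0 min the flask holds solid first end groups at 0 % and first end groups at 1.17 %. Over 10.0 min the feed rate books 24.4 mM, and the flask then holds 23.5 mM of by-product. For the neighbour flask charged with 19 mM of second end groups, the same feed rate reckons 7.79 min for that charge, shorter than 20.0 min. At 20.0 min that neighbour holds second end groups at 0 %, first end groups at 30.3 % and links at 61.3 %.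

The runs come from a simulation for substances that don't exist; scatter was added.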